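## Retrosynthetic overview

Ring atoms are called C1 (bears the heptenyl group), C2 (bears CH2OH), C3 and C4 (the cis-diol carbons), C5 (bears the butenoic acid chain) and C6 (the carbinol next to C1).

1. Late stage: the acid chain and the C4 hydroxyl are released together by lactol Wittig olefination of a γ-lactone (O4–C(=O)–CH2–C5). The heptenyl group comes from a C1 ester by Julia–Kocienski olefination, and CH2OH from a C2 enol triflate by Stille coupling.
2. The cyclohexene is made in one Lewis-acid [3+3] cyclisation that forms C3–C4 and then C1–C6. The partners are a bis(silyl enol ether) of a 4-silyloxyacetoacetate (C1–C2–C3) and a lactone acylal-aldehyde (C4–C5–C6).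
3. Enabling feature: C2 lies between C1 and C3 like the keto carbon of an acetoacetate between its α- and γ-carbons. C4(O)–C5–C6(O) is a 2-substituted malondialdehyde whose C4 oxygen and side-chain carbonyl can be tied up as a γ-butyrolactone, so the two aldehyde-level carbons become an acylal and a free aldehyde.
4. Only C5 is bought (menthyloxybutenolide, conjugate addition). C4, C3 and C6 are relayed from it in the key step.
5. Ring order: γ-lactone (purchased) → cyclohexene (step 7) → lactone opened (step 17).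

Key step: step 7

Assumption: butenolide 1 (Feringa's butenolide from (+)-menthol) is treated as purchasable; otherwise it is made from furfural by photo-oxygenation and acetalisation with (+)-menthol.
Remark: compounds that bring skeletal atoms are numbered and listed as reactants; "Reagents that add atoms" lists only the other reagents.

## Route

Step 1
Reactants: 1 (5S)-5-[(1S,2R,5S)-menthyloxy]furan-2(5H)-one; 2 vinylmagnesium bromide
Product: 3 (4R,5S)-5-[(1S,2R,5S)-menthyloxy]-4-vinyldihydrofuran-2(3H)-one (4,5-trans)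
Conditions: CH2=CHMgBr, CuBr·SMe2 (cat.), THF, −78 °C; aq. NH4Cl
Reagents that add atoms: none
Why: Copper-catalysed conjugate addition to the γ-alkoxybutenolide occurs anti to the menthyloxy group and so sets the carbon that becomes C5.

Step 2
Reactants: 3 (4R,5S)-5-menthyloxy-4-vinyldihydrofuran-2(3H)-one
Product: 4 (4R)-5-acetoxy-4-vinyldihydrofuran-2(3H)-one (anomeric mixture)
Conditions: Ac2O, AcOH, H2SO4 (cat.), 0 °C to rt
Reagents that add atoms: acetic anhydride CC(=O)OC(C)=O
Why: Acid-catalysed acetolysis exchanges the menthyl acetal for an anomeric acetate (acylal), the leaving group needed later; the vinyl-bearing stereocentre is untouched and the anomeric mixture is of no consequence.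

Step 3
Reactants: 4 (4R)-5-acetoxy-4-vinyldihydrofuran-2(3H)-one
Product: 6 (4R)-5-acetoxy-4-formyldihydrofuran-2(3H)-one, via ozonide 5 (not isolated)
Conditions: O3, CH2Cl2, −78 °C; PPh3, −78 °C to 0 °C; used crude at once
Reagents that add atoms: ozone [O-][O+]=O
Why: Ozonolysis with reductive work-up cleaves the terminal alkene to the aldehyde without touching the acylal; cold, neutral handling should keep the α-stereocentre.

Step 4
Reactants: 7 methyl 2-[(tert-butyldimethylsilyl)oxy]acetate; 8 methyl acetate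
Product: 9 methyl 4-[(tert-butyldimethylsilyl)oxy]-3-oxobutanoate
Conditions: LiN(iPr)2 (2.1 equiv), 8, THF, −78 °C; then 7, −78 to −40 °C; AcOH
Reagents that add atoms: none
Why: Crossed Claisen condensation of the lithium enolate of methyl acetate with the α-silyloxy ester; the product enolate protects the β-keto ester from further attack.

Step 5
Reactants: 9 methyl 4-[(tert-butyldimethylsilyl)oxy]-3-oxobutanoate
Product: 10 methyl (Z)-4-[(tert-butyldimethylsilyl)oxy]-3-[(triethylsilyl)oxy]but-2-enoate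
Conditions: Et3SiCl, Et3N, hexane/benzene, rt
Reagents that add atoms: chlorotriethylsilane CC[Si](Cl)(CC)CC
Why: O-Silylation of the enolised β-keto ester gives the silyl enol ether (first half of the Chan-diene synthesis).

Step 6
Reactants: 10 methyl (Z)-4-[(tert-butyldimethylsilyl)oxy]-3-[(triethylsilyl)oxy]but-2-enoate
Product: 11 4-[(tert-butyldimethylsilyl)oxy]-1-methoxy-1,3-bis[(triethylsilyl)oxy]buta-1,3-diene (geometric mixture, used crude)
Conditions: LiN(iPr)2, THF, −78 °C; Et3SiCl, −78 °C to rt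
Reagents that add atoms: chlorotriethylsilane CC[Si](Cl)(CC)CC
Why: Kinetic γ-deprotonation and O-silylation give the 1,3-bis(silyloxy)diene (Chan-type diene), a 1,3-dinucleophile at its terminal and central carbons.

Step 7
Reactants: 11 4-[(tert-butyldimethylsilyl)oxy]-1-methoxy-1,3-bis[(triethylsilyl)oxy]buta-1,3-diene; 6 (4R)-5-acetoxy-4-formyldihydrofuran-2(3H)-one
Product: 13 methyl 6-hydroxy-2-oxo-7-[(tert-butyldimethylsilyl)oxy]-4-[(triethylsilyl)oxy]-2,3,3a,4,7,7a-hexahydro-1-benzofuran-5-carboxylate (enol form; trans ring fusion; 7-OTBS cis to the lactone oxygen; 4-OTES cis to the lactone CH2), via open-chain Mukaiyama adduct 12 (not isolated)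
Conditions: Et3SiOTf (0.3 equiv), CH2Cl2, 4 Å MS, −78 °C, slow warming to −30 °C; Et3N, pH 7 buffer
Reagents that add atoms: none
Why: This is the Lewis-acid [3+3] cyclisation of a 1,3-bis(silyl enol ether) with a 1,3-dielectrophile (Chan–Brownbridge/Langer annulation, a double Mukaiyama reaction): Et3SiOTf ionises the acylal of 6 to a five-membered acyloxycarbenium ion, the terminal carbon of 11 attacks it (C3–C4), and the silyl ketene acetal left in 12 then adds to the silyl-activated aldehyde (C1–C6) in a 6-(enolexo)-exo-trig aldol closure. The step needs the acylal to react before the aldehyde and the diene terminus before its central carbon; silyl triflates activate acetal-type electrophiles well before aldehydes, and Chan-type dienes react first at the terminal carbon, so the pairing C3–C4 / C1–C6 should follow. C4 is set by attack on the lactone cation anti to the neighbouring formyl-bearing carbon (the bought centre), giving the trans-fused lactone. C3 (first addition) and C6 (ring closure) should end with both oxygens pseudoaxial beside the fully substituted enol double bond (allylic 1,2-strain), which is the target arrangement; both can equilibrate, C6 by reversible silyl aldol and C3 as the position α to the C2 carbonyl. The aldolate is silylated in the catalytic cycle, so 13 should emerge as its C6 triethylsilyl ether, protected against retro-aldol and dehydration.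

Step 8
Reactants: 13 bicyclic enol β-keto ester
Product: 14 methyl 2-oxo-7-[(tert-butyldimethylsilyl)oxy]-4-[(triethylsilyl)oxy]-6-{[(trifluoromethyl)sulfonyl]oxy}-2,3,3a,4,7,7a-hexahydro-1-benzofuran-5-carboxylate
Conditions: Tf2O, iPr2NEt, CH2Cl2, −78 °C
Reagents that add atoms: trifluoromethanesulfonic anhydride O=S(=O)(OS(=O)(=O)C(F)(F)F)C(F)(F)F
Why: O-Triflation of the enolised β-keto ester gives the vinyl triflate; low temperature avoids β-elimination of the silyloxy groups.

Step 9
Reactants: 15 (tributylstannyl)methanol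
Product: 16 tributyl{[(tert-butyldimethylsilyl)oxy]methyl}stannane
Conditions: tBuMe2SiCl, imidazole, DMF, rt
Reagents that add atoms: tert-butyldimethylsilyl chloride CC(C)(C)[Si](C)(C)Cl
Why: Standard silylation of a primary alcohol.

Step 10
Reactants: 14 vinyl triflate; 16 tributyl{[(tert-butyldimethylsilyl)oxy]methyl}stannane
Product: 17 methyl 6-{[(tert-butyldimethylsilyl)oxy]methyl}-2-oxo-7-[(tert-butyldimethylsilyl)oxy]-4-[(triethylsilyl)oxy]-2,3,3a,4,7,7a-hexahydro-1-benzofuran-5-carboxylate
Conditions: Pd(PPh3)4 (10 mol %), LiCl, 1,4-dioxane, 90 °C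
Reagents that add atoms: none
Why: Stille (Kosugi–Migita) coupling of the electron-poor vinyl triflate transfers the oxygenated methyl group in preference to butyl and installs the future CH2OH carbon at C2; the silyl ether prevents lactonisation onto the neighbouring ester.

Step 11
Reactants: 17 ester lactone
Product: 18 5-(hydroxymethyl)-6-{[(tert-butyldimethylsilyl)oxy]methyl}-7-[(tert-butyldimethylsilyl)oxy]-4-[(triethylsilyl)oxy]-2,3,3a,4,7,7a-hexahydro-1-benzofuran-2-ol (lactol, anomeric mixture)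
Conditions: iBu2AlH (4 equiv), CH2Cl2, −78 to −40 °C; aq. potassium sodium tartrate
Reagents that add atoms: none
Why: DIBAL-H reduces the conjugated methyl ester to the allylic alcohol and the γ-lactone to the lactol (aluminium hemiacetal stable at low temperature); silyl ethers are inert.

Step 12
Reactants: 18 allylic alcohol lactol
Product: 19 6-{[(tert-butyldimethylsilyl)oxy]methyl}-2-oxo-7-[(tert-butyldimethylsilyl)oxy]-4-[(triethylsilyl)oxy]-2,3,3a,4,7,7a-hexahydro-1-benzofuran-5-carbaldehyde
Conditions: PhI(OAc)2 (2.5 equiv), TEMPO (0.2 equiv), CH2Cl2, rt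
Reagents that add atoms: none
Why: TEMPO/PhI(OAc)2 oxidation takes the primary allylic alcohol to the enal and the lactol back to the lactone without over-oxidation, so the two carbonyl sites are now differentiated.

Step 13
Reactants: 20 1-phenyl-1H-tetrazole-5-thiol; 21 1-bromohexane
Product: 22 5-(hexylsulfanyl)-1-phenyl-1H-tetrazole
Conditions: K2CO3, acetone, reflux
Reagents that add atoms: none
Why: S-Alkylation of the thiolate (SN2).

Step 14
Reactants: 22 5-(hexylsulfanyl)-1-phenyl-1H-tetrazole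
Product: 23 5-(hexylsulfonyl)-1-phenyl-1H-tetrazole
Conditions: (NH4)6Mo7O24·4H2O (cat.), 30% H2O2, EtOH, 0 °C to rt
Reagents that add atoms: hydrogen peroxide OO
Why: Molybdate-catalysed oxidation of the sulfide to the sulfone.

Step 15
Reactants: 19 enal lactone; 23 5-(hexylsulfonyl)-1-phenyl-1H-tetrazole
Product: 24 5-[(E)-hept-1-en-1-yl]-6-{[(tert-butyldimethylsilyl)oxy]methyl}-7-[(tert-butyldimethylsilyl)oxy]-4-[(triethylsilyl)oxy]-3a,4,7,7a-tetrahydro-1-benzofuran-2(3H)-one
Conditions: 23, KN(SiMe3)2, DME, −60 °C; then 19, −60 °C to rt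
Reagents that add atoms: none
Why: Julia–Kocienski olefination (addition, Smiles rearrangement, elimination) should give the (E)-disubstituted alkene; the sulfonyl anion is preformed so that the lactone is not enolised.

Step 16
Reactants: 24 dienyl lactone
Product: 25 5-[(E)-hept-1-en-1-yl]-6-{[(tert-butyldimethylsilyl)oxy]methyl}-7-[(tert-butyldimethylsilyl)oxy]-4-[(triethylsilyl)oxy]-2,3,3a,4,7,7a-hexahydro-1-benzofuran-2-ol (lactol, anomeric mixture)
Conditions: iBu2AlH (1.2 equiv), CH2Cl2, −78 °C; aq. potassium sodium tartrate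
Reagents that add atoms: none
Why: Partial DIBAL-H reduction of the γ-lactone to the lactol at low temperature.

Step 17
Reactants: 25 lactol; 26 ethyl 2-(triphenyl-λ5-phosphanylidene)propanoate
Product: 27 ethyl (2E)-4-[3-[(E)-hept-1-en-1-yl]-6-hydroxy-4-{[(tert-butyldimethylsilyl)oxy]methyl}-5-[(tert-butyldimethylsilyl)oxy]-2-[(triethylsilyl)oxy]cyclohex-3-en-1-yl]-2-methylbut-2-enoate (ring configuration as in 29)
Conditions: 26 (3 equiv), toluene, 80 °C
Reagents that add atoms: none
Why: Wittig olefination of the lactol through its open hydroxy-aldehyde form with the stabilised α-methyl ylide gives the (E)-trisubstituted enoate and frees the C4 hydroxyl.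

Step 18
Reactants: 27 ethyl ester
Product: 28 (2E)-4-[3-[(E)-hept-1-en-1-yl]-6-hydroxy-4-{[(tert-butyldimethylsilyl)oxy]methyl}-5-[(tert-butyldimethylsilyl)oxy]-2-[(triethylsilyl)oxy]cyclohex-3-en-1-yl]-2-methylbut-2-enoic acid
Conditions: LiOH·H2O, THF/MeOH/H2O, rt; 1 M HCl to pH 4
Reagents that add atoms: lithium hydroxide [Li+].[OH-]
Why: Saponification of the ethyl ester while the silyl ethers are still in place.

Step 19
Reactants: 28 silylated acid
Product: 29 pestallic acid P
Conditions: HF·pyridine, pyridine/THF, 0 °C to rt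
Reagents that add atoms: none
Why: Fluoride-mediated cleavage of the three silyl ethers releases the C3, C6 and primary hydroxyls without touching the diene or the enoic acid.

## Compound list

1 | (5S)-5-[(1S,2R,5S)-menthyloxy]furan-2(5H)-one | O=C1C=C[C@@H](O[C@H]2C[C@@H](C)CC[C@@H]2C(C)C)O1 | starting material
2 | vinylmagnesium bromide | C=C[Mg]Br | starting material
3 | (4R,5S)-5-[(1S,2R,5S)-menthyloxy]-4-vinyldihydrofuran-2(3H)-one | O=C1C[C@H](C=C)[C@@H](O[C@H]2C[C@@H](C)CC[C@@H]2C(C)C)O1 | intermediate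
4 | (4R)-5-acetoxy-4-vinyldihydrofuran-2(3H)-one (anomeric mixture) | O=C1C[C@H](C=C)C(OC(C)=O)O1 | intermediate
5 | ozonide (1,2,4-trioxolane) of 4 | O=C1C[C@H](C2OCOO2)C(OC(C)=O)O1 | intermediate
6 | (4R)-5-acetoxy-4-formyldihydrofuran-2(3H)-one (anomeric mixture) | O=C1C[C@H](C=O)C(OC(C)=O)O1 | intermediate
7 | methyl 2-[(tert-butyldimethylsilyl)oxy]acetate | COC(=O)CO[Si](C)(C)C(C)(C)C | starting material
8 | methyl acetate | COC(C)=O | starting material
9 | methyl 4-[(tert-butyldimethylsilyl)oxy]-3-oxobutanoate | COC(=O)CC(=O)CO[Si](C)(C)C(C)(C)C | intermediate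
10 | methyl (Z)-4-[(tert-butyldimethylsilyl)oxy]-3-[(triethylsilyl)oxy]but-2-enoate | COC(=O)/C=C(\O[Si](CC)(CC)CC)CO[Si](C)(C)C(C)(C)C | intermediate
11 | 4-[(tert-butyldimethylsilyl)oxy]-1-methoxy-1,3-bis[(triethylsilyl)oxy]buta-1,3-diene (geometric mixture) | COC(O[Si](CC)(CC)CC)=CC(O[Si](CC)(CC)CC)=CO[Si](C)(C)C(C)(C)C | intermediate
12 | open-chain Mukaiyama adduct: silyl ketene acetal of methyl 4-[(tert-butyldimethylsilyl)oxy]-4-(trans-3-formyl-5-oxotetrahydrofuran-2-yl)-3-oxobutanoate | COC(O[Si](CC)(CC)CC)=CC(=O)[C@@H](O[Si](C)(C)C(C)(C)C)[C@H]1OC(=O)C[C@@H]1C=O | intermediate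
13 | methyl 6-hydroxy-2-oxo-7-[(tert-butyldimethylsilyl)oxy]-4-[(triethylsilyl)oxy]-2,3,3a,4,7,7a-hexahydro-1-benzofuran-5-carboxylate | COC(=O)C1=C(O)[C@@H](O[Si](C)(C)C(C)(C)C)[C@H]2OC(=O)C[C@@H]2[C@@H]1O[Si](CC)(CC)CC | intermediate
14 | 6-triflyloxy analogue of 13 (vinyl triflate) | COC(=O)C1=C(OS(=O)(=O)C(F)(F)F)[C@@H](O[Si](C)(C)C(C)(C)C)[C@H]2OC(=O)C[C@@H]2[C@@H]1O[Si](CC)(CC)CC | intermediate
15 | (tributylstannyl)methanol | CCCC[Sn](CCCC)(CCCC)CO | starting material
16 | tributyl{[(tert-butyldimethylsilyl)oxy]methyl}stannane | CCCC[Sn](CCCC)(CCCC)CO[Si](C)(C)C(C)(C)C | intermediate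
17 | methyl 6-{[(tert-butyldimethylsilyl)oxy]methyl}-2-oxo-7-[(tert-butyldimethylsilyl)oxy]-4-[(triethylsilyl)oxy]-2,3,3a,4,7,7a-hexahydro-1-benzofuran-5-carboxylate | COC(=O)C1=C(CO[Si](C)(C)C(C)(C)C)[C@@H](O[Si](C)(C)C(C)(C)C)[C@H]2OC(=O)C[C@@H]2[C@@H]1O[Si](CC)(CC)CC | intermediate
18 | 5-(hydroxymethyl) lactol from 17 (anomeric mixture) | OCC1=C(CO[Si](C)(C)C(C)(C)C)[C@@H](O[Si](C)(C)C(C)(C)C)[C@H]2OC(O)C[C@@H]2[C@@H]1O[Si](CC)(CC)CC | intermediate
19 | 5-carbaldehyde lactone | O=CC1=C(CO[Si](C)(C)C(C)(C)C)[C@@H](O[Si](C)(C)C(C)(C)C)[C@H]2OC(=O)C[C@@H]2[C@@H]1O[Si](CC)(CC)CC | intermediate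
20 | 1-phenyl-1H-tetrazole-5-thiol | SC1=NN=NN1c1ccccc1 | starting material
21 | 1-bromohexane | CCCCCCBr | starting material
22 | 5-(hexylsulfanyl)-1-phenyl-1H-tetrazole | CCCCCCSC1=NN=NN1c1ccccc1 | intermediate
23 | 5-(hexylsulfonyl)-1-phenyl-1H-tetrazole | CCCCCCS(=O)(=O)C1=NN=NN1c1ccccc1 | intermediate
24 | 5-[(E)-hept-1-en-1-yl] lactone | CCCCC/C=C/C1=C(CO[Si](C)(C)C(C)(C)C)[C@@H](O[Si](C)(C)C(C)(C)C)[C@H]2OC(=O)C[C@@H]2[C@@H]1O[Si](CC)(CC)CC | intermediate
25 | 5-[(E)-hept-1-en-1-yl] lactol (anomeric mixture) | CCCCC/C=C/C1=C(CO[Si](C)(C)C(C)(C)C)[C@@H](O[Si](C)(C)C(C)(C)C)[C@H]2OC(O)C[C@@H]2[C@@H]1O[Si](CC)(CC)CC | intermediate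
26 | ethyl 2-(triphenyl-λ5-phosphanylidene)propanoate | CCOC(=O)C(C)=P(c1ccccc1)(c1ccccc1)c1ccccc1 | starting material
27 | tris-silylated ethyl ester of the target | CCCCC/C=C/C1=C(CO[Si](C)(C)C(C)(C)C)[C@@H](O[Si](C)(C)C(C)(C)C)[C@@H](O)[C@H](C/C=C(\C)C(=O)OCC)[C@@H]1O[Si](CC)(CC)CC | intermediate
28 | tris-silylated acid | CCCCC/C=C/C1=C(CO[Si](C)(C)C(C)(C)C)[C@@H](O[Si](C)(C)C(C)(C)C)[C@@H](O)[C@H](C/C=C(\C)C(=O)O)[C@@H]1O[Si](CC)(CC)CC | intermediate
29 | pestallic acid P | CCCCC/C=C/C1=C(CO)[C@@H](O)[C@@H](O)[C@H](C/C=C(\C)C(=O)O)[C@@H]1O | target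

## Step count and risks

Total step count: 19. Longest linear sequence: 13 steps (1–3, 7, 8, 10–12, 15–19; the branch 4–6 is equally long up to step 7).

Steps most likely to fail:

**Step 7.** The acyloxycarbenium ion may lose the proton at the formyl-bearing carbon, or aldehyde 6 may eliminate acetic acid, which would erase the bought stereocentre. The diene may also attack the aldehyde first, and equilibration at C3 and C6 may be incomplete. The fallback sets out from 4 and 11 and returns at 13; it makes the two bonds in separate operations and unveils the aldehyde only after the first. Diene 11 is added to vinyl acylal 4 (Et3SiOTf, CH2Cl2, −78 °C, aqueous work-up) in a single Mukaiyama substitution to give methyl 4-[(tert-butyldimethylsilyl)oxy]-3-oxo-4-(trans-5-oxo-3-vinyltetrahydrofuran-2-yl)butanoate F1. Ozonolysis (O3, then PPh3) gives the corresponding formyl keto ester F2. A separate soft-enolisation aldol (MgBr2·OEt2, iPr2NEt, CH2Cl2, 0 °C) closes it to the 4-hydroxy bicyclic β-keto ester F3, and silylation (Et3SiCl, imidazole) gives 13.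

**Step 10.** Transfer of the sp3 stannane group may be slow, with competing butyl transfer and protodestannylation. The fallback sets out from 14 and returns at 17. Suzuki coupling with potassium vinyltrifluoroborate (PdCl2(dppf), Et3N, n-PrOH, 80 °C) gives the 6-vinyl diene ester F4. Selective cleavage of the terminal alkene (OsO4 cat., NaIO4, 2,6-lutidine, dioxane/H2O) gives the 6-formyl enoate F5. Luche reduction (NaBH4, CeCl3·7H2O, MeOH, −78 °C) gives the 6-(hydroxymethyl) enoate F6, which is silylated in the same flask (tBuMe2SiCl, imidazole) before it can lactonise, giving 17.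

**Step 15.** E-selectivity may erode with the hindered conjugated aldehyde, and the sulfonyl anion may attack or enolise the lactone. The fallback sets out from 19 and returns at 24. Takai iodo-olefination (CrCl2, CHI3, THF, 0 °C) gives the (E)-2-iodovinyl lactone F7, and Negishi coupling with n-pentylzinc bromide (PdCl2(dppf), THF, rt) gives 24.

Further compounds
F1 | step 7 | methyl 4-[(tert-butyldimethylsilyl)oxy]-3-oxo-4-(trans-5-oxo-3-vinyltetrahydrofuran-2-yl)butanoate | COC(=O)CC(=O)[C@@H](O[Si](C)(C)C(C)(C)C)[C@H]1OC(=O)C[C@@H]1C=C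
F2 | step 7 | methyl 4-[(tert-butyldimethylsilyl)oxy]-4-(trans-3-formyl-5-oxotetrahydrofuran-2-yl)-3-oxobutanoate | COC(=O)CC(=O)[C@@H](O[Si](C)(C)C(C)(C)C)[C@H]1OC(=O)C[C@@H]1C=O
F3 | step 7 | methyl 4,6-dihydroxy-2-oxo-7-[(tert-butyldimethylsilyl)oxy]-2,3,3a,4,7,7a-hexahydro-1-benzofuran-5-carboxylate | COC(=O)C1=C(O)[C@@H](O[Si](C)(C)C(C)(C)C)[C@H]2OC(=O)C[C@@H]2[C@@H]1O
F4 | step 10 | methyl 6-vinyl-2-oxo-7-[(tert-butyldimethylsilyl)oxy]-4-[(triethylsilyl)oxy]-2,3,3a,4,7,7a-hexahydro-1-benzofuran-5-carboxylate | COC(=O)C1=C(C=C)[C@@H](O[Si](C)(C)C(C)(C)C)[C@H]2OC(=O)C[C@@H]2[C@@H]1O[Si](CC)(CC)CC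
F5 | step 10 | methyl 6-formyl-2-oxo-7-[(tert-butyldimethylsilyl)oxy]-4-[(triethylsilyl)oxy]-2,3,3a,4,7,7a-hexahydro-1-benzofuran-5-carboxylate | COC(=O)C1=C(C=O)[C@@H](O[Si](C)(C)C(C)(C)C)[C@H]2OC(=O)C[C@@H]2[C@@H]1O[Si](CC)(CC)CC
F6 | step 10 | methyl 6-(hydroxymethyl)-2-oxo-7-[(tert-butyldimethylsilyl)oxy]-4-[(triethylsilyl)oxy]-2,3,3a,4,7,7a-hexahydro-1-benzofuran-5-carboxylate | COC(=O)C1=C(CO)[C@@H](O[Si](C)(C)C(C)(C)C)[C@H]2OC(=O)C[C@@H]2[C@@H]1O[Si](CC)(CC)CC
F7 | step 15 | 5-[(E)-2-iodovinyl]-6-{[(tert-butyldimethylsilyl)oxy]methyl}-7-[(tert-butyldimethylsilyl)oxy]-4-[(triethylsilyl)oxy]-3a,4,7,7a-tetrahydro-1-benzofuran-2(3H)-one | I/C=C/C1=C(CO[Si](C)(C)C(C)(C)C)[C@@H](O[Si](C)(C)C(C)(C)C)[C@H]2OC(=O)C[C@@H]2[C@@H]1O[Si](CC)(CC)CC
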